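**Plan**
- Retrosynthesis: cut the sulfate S–O bond first, then the two O–CH3 bonds, then C2–Br and C3–Br together back to a C2–C3 aryne. The aryne comes from an ortho-silylaryl triflate (C3–Si, C2–OTf). The side-chain C=C (Wittig) leads back to 2-hydroxy-4,5-dimethoxybenzaldehyde.
- Enabling feature: on the single benzene ring the two bromines sit on adjacent C2 and C3, between the side-chain carbon C1 and the oxygenated C4 (C5 OH, C6 H). This is the footprint of a 3,6-disubstituted C2–C3 aryne, and the C2 oxygen of a 1,2,4-trioxygenated arene supplies the triflate.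
- Forward: no ring is formed. The two-carbon chain is completed first (methylenation, anti-Markovnikov hydroboration). C3 is then silylated by carbamate-directed lithiation, C2 is triflated, the aryne is dibrominated, and the product is unmasked and sulfated.
- Stereochemistry: none to set; the target is achiral.

Key step: step 8

Assumption: the target has no stereocentre, so no enantiomer has to be selected; it is taken as the free hydrogen sulfate as drawn, liberated on acid-form resin (a sodium salt would store better).

Step 1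
Reactants: 1 2-hydroxy-4,5-dimethoxybenzaldehyde; 2 N,N-diethylcarbamoyl chloride
Product: 3 2-formyl-4,5-dimethoxyphenyl N,N-diethylcarbamate
Conditions: K2CO3, MeCN, reflux
Reagents that add atoms: N,N-diethylcarbamoyl chloride, CCN(CC)C(=O)Cl
Why: O-carbamoylation of the acidic salicylaldehyde phenoxide masks the phenol (preventing lactol or benzofuran formation during homologation) and installs the group that later directs lithiation.

Step 2
Reactants: 3 2-formyl-4,5-dimethoxyphenyl N,N-diethylcarbamate; 4 methyltriphenylphosphonium bromide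
Product: 5 2-ethenyl-4,5-dimethoxyphenyl N,N-diethylcarbamate
Conditions: Ph3PCH3Br, KOtBu, THF, 0 °C → rt
Reagents that add atoms: methyltriphenylphosphonium bromide, C[P+](c1ccccc1)(c1ccccc1)c1ccccc1.[Br-]
Why: Wittig methylenation of an aryl aldehyde with the unstabilised ylide should proceed cleanly, the N,N-dialkyl carbamate being inert to the ylide.

Step 3
Reactants: 5 2-ethenyl-4,5-dimethoxyphenyl N,N-diethylcarbamate; 6 9-borabicyclo[3.3.1]nonane; 7 hydrogen peroxide
Product: 9 2-(2-hydroxyethyl)-4,5-dimethoxyphenyl N,N-diethylcarbamate, via B-alkyl-9-BBN 8 (not isolated)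
Conditions: 9-BBN, THF, 0 °C → rt; then aq. NaOH, 30% H2O2, 0 °C
Reagents that add atoms: hydrogen peroxide, OO
Why: Hydroboration–oxidation of a styrene with the bulky 9-BBN places boron on the terminal carbon and, after oxidation with retention, gives the primary alcohol; the carbamate is not reduced by the borane and should tolerate cold aqueous hydroxide.

Step 4
Reactants: 9 2-(2-hydroxyethyl)-4,5-dimethoxyphenyl N,N-diethylcarbamate; 10 chlorotriisopropylsilane
Product: 11 4,5-dimethoxy-2-[2-(triisopropylsilyloxy)ethyl]phenyl N,N-diethylcarbamate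
Conditions: TIPSCl, imidazole, DMF, rt
Reagents that add atoms: chlorotriisopropylsilane, CC(C)[Si](Cl)(C(C)C)C(C)C
Why: Imidazole-promoted silylation of a primary alcohol gives a bulky silyl ether that should withstand alkyllithium, hydride, triflic anhydride and a limited dose of fluoride.

Step 5
Reactants: 11 4,5-dimethoxy-2-[2-(triisopropylsilyloxy)ethyl]phenyl N,N-diethylcarbamate; 12 sec-butyllithium; 13 chlorotrimethylsilane
Product: 15 3,4-dimethoxy-2-(trimethylsilyl)-6-[2-(triisopropylsilyloxy)ethyl]phenyl N,N-diethylcarbamate, via aryllithium 14 (not isolated)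
Conditions: s-BuLi, TMEDA, THF, −78 °C; then TMSCl, −78 °C → rt
Reagents that add atoms: chlorotrimethylsilane, C[Si](C)(C)Cl
Why: Directed ortho-metalation occurs at the only ring hydrogen ortho to the carbamate, which lies between the carbamate and a methoxy group and is activated by both; quenching at −78 °C precedes anionic Fries rearrangement and kinetic ring lithiation should outrun benzylic deprotonation.

Step 6
Reactants: 15 3,4-dimethoxy-2-(trimethylsilyl)-6-[2-(triisopropylsilyloxy)ethyl]phenyl N,N-diethylcarbamate
Product: 16 3,4-dimethoxy-2-(trimethylsilyl)-6-[2-(triisopropylsilyloxy)ethyl]phenol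
Conditions: LiAlH4, THF, 0 °C → reflux; Rochelle salt work-up
Reagents that add atoms: none
Why: Hydride reduction of the aryl carbamate reaches the hindered carbonyl, expels the phenoxide and takes the carbamoyl carbon to an N-methyl group, while aryl–Si and Si–O bonds are inert to hydride.

Step 7
Reactants: 16 3,4-dimethoxy-2-(trimethylsilyl)-6-[2-(triisopropylsilyloxy)ethyl]phenol; 17 trifluoromethanesulfonic anhydride
Product: 18 3,4-dimethoxy-2-(trimethylsilyl)-6-[2-(triisopropylsilyloxy)ethyl]phenyl trifluoromethanesulfonate
Conditions: Tf2O, pyridine, CH2Cl2, 0 °C → rt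
Reagents that add atoms: trifluoromethanesulfonic anhydride, O=S(=O)(OS(=O)(=O)C(F)(F)F)C(F)(F)F
Why: O-sulfonylation of an ortho-silylphenol with triflic anhydride and pyridine is the standard entry to ortho-silylaryl triflates and tolerates ortho substitution on both sides.

Step 8
Reactants: 18 3,4-dimethoxy-2-(trimethylsilyl)-6-[2-(triisopropylsilyloxy)ethyl]phenyl trifluoromethanesulfonate; 19 1,2-dibromotetrachloroethane; 20 potassium bromide
Product: 23 [2-(2,3-dibromo-4,5-dimethoxyphenyl)ethoxy]triisopropylsilane, via aryne 21 (not isolated), via ortho-bromoaryl potassium 22 (not isolated)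
Conditions: KF (3 equiv), 18-crown-6, KBr (1.5 equiv), BrCl2C–CCl2Br (2 equiv), THF, 0 °C → rt
Reagents that add atoms: 1,2-dibromotetrachloroethane, ClC(Cl)(Br)C(Cl)(Cl)Br; potassium bromide, [K+].[Br-]
Why: Fluoride attacks the trimethylsilyl group at C3 and the silicate expels triflate from C2 to give the C2–C3 aryne 21; bromide adds to the strained triple bond, expected mainly at C2 so that the carbanion sits at C3 beside the inductively stabilising methoxy group (22), and this anion takes Br+ from 1,2-dibromotetrachloroethane, which collapses to tetrachloroethene and returns bromide to the chain. The closest known reaction type is the fluoride-induced vicinal dihalogenation of arynes from ortho-silylaryl triflates with a halide/electrophilic-halogen pair, a three-component aryne 1,2-difunctionalisation. No ring is closed and no stereocentre is formed. The orientation of bromide addition is irrelevant because both new substituents are bromine and either orientation converges on 23. The selectivity needed is chemoselectivity: the perhaloethane is a soft Br+ donor that should neither ipso-bromodesilylate the electron-rich aryl silane nor brominate C6–H, THF offers no acidic proton to quench 22, and the bulky TIPS ether with a limited excess of fluoride keeps the side-chain oxygen from being unmasked and closing a dihydrobenzofuran onto the aryne.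

Step 9
Reactants: 23 [2-(2,3-dibromo-4,5-dimethoxyphenyl)ethoxy]triisopropylsilane
Product: 24 2-(2,3-dibromo-4,5-dimethoxyphenyl)ethanol
Conditions: TBAF, THF, 0 °C → rt
Reagents that add atoms: none
Why: Fluoride-mediated desilylation of a primary silyl ether is driven by the Si–F bond, and the aryl bromides and methyl ethers are untouched.

Step 10
Reactants: 24 2-(2,3-dibromo-4,5-dimethoxyphenyl)ethanol; 25 boron tribromide
Product: 27 3,4-dibromo-5-(2-hydroxyethyl)benzene-1,2-diol, via boron ester 26 (not isolated)
Conditions: BBr3 (3.5 equiv), CH2Cl2, −78 → 0 °C; then H2O, 0 °C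
Reagents that add atoms: none
Why: Lewis-acid O-demethylation of aryl methyl ethers with BBr3 (boron coordination, then SN2 removal of methyl by bromide) leaves the aryl bromides intact, and keeping the primary alkoxyborane at or below 0 °C should let it hydrolyse back to the alcohol on work-up.

Step 11
Reactants: 27 3,4-dibromo-5-(2-hydroxyethyl)benzene-1,2-diol; 28 phenylboronic acid; 29 sulfur trioxide–pyridine complex
Product: 32 2-(2,3-dibromo-4,5-dihydroxyphenyl)ethyl hydrogen sulfate, via phenylboronate 30 (not isolated), via sulfated phenylboronate 31 (not isolated)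
Conditions: PhB(OH)2 (1.05 equiv), pyridine/toluene, azeotropic evaporation; SO3·pyridine, pyridine, 0 °C → rt; H2O, Et2O wash; Dowex 50W (H+), lyophilise cold
Reagents that add atoms: sulfur trioxide–pyridine complex, O=S(=O)([O-])[n+]1ccccc1
Why: Cyclic arylboronate formation is specific for the two adjacent catechol oxygens, so the primary alcohol is the only free hydroxyl for O-sulfation by SO3·pyridine; the boronate then hydrolyses in water, phenylboronic acid is extracted, and the acid resin delivers the hydrogen sulfate.

**Compound list**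
1 | 2-hydroxy-4,5-dimethoxybenzaldehyde | COc1cc(O)c(C=O)cc1OC | starting material
2 | N,N-diethylcarbamoyl chloride | CCN(CC)C(=O)Cl | starting material
3 | 2-formyl-4,5-dimethoxyphenyl N,N-diethylcarbamate | CCN(CC)C(=O)Oc1cc(OC)c(OC)cc1C=O | intermediate
4 | methyltriphenylphosphonium bromide | C[P+](c1ccccc1)(c1ccccc1)c1ccccc1.[Br-] | starting material
5 | 2-ethenyl-4,5-dimethoxyphenyl N,N-diethylcarbamate | CCN(CC)C(=O)Oc1cc(OC)c(OC)cc1C=C | intermediate
6 | 9-borabicyclo[3.3.1]nonane (9-BBN) | B1C2CCCC1CCC2 | starting material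
7 | hydrogen peroxide | OO | starting material
8 | 2-[2-(9-borabicyclo[3.3.1]nonan-9-yl)ethyl]-4,5-dimethoxyphenyl N,N-diethylcarbamate (not isolated) | CCN(CC)C(=O)Oc1cc(OC)c(OC)cc1CCB1C2CCCC1CCC2 | intermediate
9 | 2-(2-hydroxyethyl)-4,5-dimethoxyphenyl N,N-diethylcarbamate | CCN(CC)C(=O)Oc1cc(OC)c(OC)cc1CCO | intermediate
10 | chlorotriisopropylsilane | CC(C)[Si](Cl)(C(C)C)C(C)C | starting material
11 | 4,5-dimethoxy-2-[2-(triisopropylsilyloxy)ethyl]phenyl N,N-diethylcarbamate | CCN(CC)C(=O)Oc1cc(OC)c(OC)cc1CCO[Si](C(C)C)(C(C)C)C(C)C | intermediate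
12 | sec-butyllithium | [Li]C(C)CC | starting material
13 | chlorotrimethylsilane | C[Si](C)(C)Cl | starting material
14 | 2-lithio-3,4-dimethoxy-6-[2-(triisopropylsilyloxy)ethyl]phenyl N,N-diethylcarbamate (not isolated) | CCN(CC)C(=O)Oc1c([Li])c(OC)c(OC)cc1CCO[Si](C(C)C)(C(C)C)C(C)C | intermediate
15 | 3,4-dimethoxy-2-(trimethylsilyl)-6-[2-(triisopropylsilyloxy)ethyl]phenyl N,N-diethylcarbamate | CCN(CC)C(=O)Oc1c([Si](C)(C)C)c(OC)c(OC)cc1CCO[Si](C(C)C)(C(C)C)C(C)C | intermediate
16 | 3,4-dimethoxy-2-(trimethylsilyl)-6-[2-(triisopropylsilyloxy)ethyl]phenol | Oc1c([Si](C)(C)C)c(OC)c(OC)cc1CCO[Si](C(C)C)(C(C)C)C(C)C | intermediate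
17 | trifluoromethanesulfonic anhydride | O=S(=O)(OS(=O)(=O)C(F)(F)F)C(F)(F)F | starting material
18 | 3,4-dimethoxy-2-(trimethylsilyl)-6-[2-(triisopropylsilyloxy)ethyl]phenyl trifluoromethanesulfonate | CC(C)[Si](C(C)C)(C(C)C)OCCc1cc(OC)c(OC)c([Si](C)(C)C)c1OS(=O)(=O)C(F)(F)F | intermediate
19 | 1,2-dibromotetrachloroethane | ClC(Cl)(Br)C(Cl)(Cl)Br | starting material
20 | potassium bromide | [K+].[Br-] | starting material
21 | 3,4-dimethoxy-6-[2-(triisopropylsilyloxy)ethyl]-1,2-didehydrobenzene (aryne, not isolated) | CC(C)[Si](C(C)C)(C(C)C)OCCC1=CC(OC)=C(OC)C#C1 | intermediate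
22 | 2-bromo-5,6-dimethoxy-3-[2-(triisopropylsilyloxy)ethyl]phenylpotassium (not isolated) | CC(C)[Si](C(C)C)(C(C)C)OCCc1cc(OC)c(OC)[c-]c1Br.[K+] | intermediate
23 | [2-(2,3-dibromo-4,5-dimethoxyphenyl)ethoxy]triisopropylsilane | CC(C)[Si](C(C)C)(C(C)C)OCCc1cc(OC)c(OC)c(Br)c1Br | intermediate
24 | 2-(2,3-dibromo-4,5-dimethoxyphenyl)ethanol | OCCc1cc(OC)c(OC)c(Br)c1Br | intermediate
25 | boron tribromide | BrB(Br)Br | starting material
26 | 2-(2,4,5-tribromo-1,3,2-benzodioxaborol-6-yl)ethyl dibromoborinate (not isolated) | BrB(Br)OCCc1cc2OB(Br)Oc2c(Br)c1Br | intermediate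
27 | 3,4-dibromo-5-(2-hydroxyethyl)benzene-1,2-diol | OCCc1cc(O)c(O)c(Br)c1Br | intermediate
28 | phenylboronic acid | OB(O)c1ccccc1 | starting material
29 | sulfur trioxide–pyridine complex | O=S(=O)([O-])[n+]1ccccc1 | starting material
30 | 2-(4,5-dibromo-2-phenyl-1,3,2-benzodioxaborol-6-yl)ethanol (not isolated) | OCCc1cc2OB(c3ccccc3)Oc2c(Br)c1Br | intermediate
31 | pyridinium 2-(4,5-dibromo-2-phenyl-1,3,2-benzodioxaborol-6-yl)ethyl sulfate (not isolated) | [O-]S(=O)(=O)OCCc1cc2OB(c3ccccc3)Oc2c(Br)c1Br.c1cc[nH+]cc1 | intermediate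
32 | 2-(2,3-dibromo-4,5-dihydroxyphenyl)ethyl hydrogen sulfate | O=S(=O)(O)OCCc1cc(O)c(O)c(Br)c1Br | target

**Step count and risks**
Total steps: 11. Longest linear sequence: 11 (fully linear from 1).

Steps most likely to fail:

1. Step 8. The ortho-bromoaryl anion may be protonated faster than it takes bromine, the aryl silane may be bromodesilylated before the elimination is triggered, or fluoride may unmask the side-chain oxygen, which then adds to the aryne. The fallback sets out from 18 and returns at 23. The aryne from 18 would be generated with CsF in MeCN in the presence of I2, whose σ-bond insertion is a well-established vicinal dihalogenation of arynes, to give [2-(2,3-diiodo-4,5-dimethoxyphenyl)ethoxy]triisopropylsilane F1. Iodine–magnesium exchange with iPrMgCl·LiCl in THF at −78 °C, expected at the iodine beside the methoxy group, should give 2-iodo-5,6-dimethoxy-3-[2-(triisopropylsilyloxy)ethyl]phenylmagnesium chloride F2. Cold bromination of F2 with 1,2-dibromotetrachloroethane should give [2-(3-bromo-2-iodo-4,5-dimethoxyphenyl)ethoxy]triisopropylsilane F3. A second exchange at the remaining iodine (iodine reacts in preference to bromine) should give 2-bromo-3,4-dimethoxy-6-[2-(triisopropylsilyloxy)ethyl]phenylmagnesium chloride F4, and the same Br+ quench returns 23.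

2. Step 10. Bromide may displace the boron-activated primary oxygen, turning the alcohol into the alkyl bromide, and the methoxy group next to bromine may be cleaved incompletely. The fallback sets out from 24 and returns at 27. The alcohol would be acetylated (Ac2O, pyridine, DMAP) to 2-(2,3-dibromo-4,5-dimethoxyphenyl)ethyl acetate F5. BBr3 in CH2Cl2 at −78 → 0 °C should then give 2-(2,3-dibromo-4,5-dihydroxyphenyl)ethyl acetate F6 with the side-chain oxygen shielded as the ester. Acidic methanolysis (HCl in MeOH, rt), under which the catechol is not oxidised, returns 27.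

3. Step 11. The boronate may open in pyridine so that a phenolic oxygen is sulfated, water left from esterification may consume the sulfating agent, and the alkyl sulfate may hydrolyse during isolation in the acid form. The fallback sets out from 27 and returns at 32. The catechol would be fixed as a covalent acetal with 2,2-dimethoxypropane and catalytic camphorsulfonic acid in toluene at reflux, giving 2-(4,5-dibromo-2,2-dimethyl-1,3-benzodioxol-6-yl)ethanol F7. Sulfation of the alcohol with SO3·pyridine should give 2-(4,5-dibromo-2,2-dimethyl-1,3-benzodioxol-6-yl)ethyl hydrogen sulfate F8. Brief treatment with TFA/H2O at 0 °C, which the alkyl sulfate should survive, removes the acetonide and returns 32.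

Further compounds
F1 | step 8 | [2-(2,3-diiodo-4,5-dimethoxyphenyl)ethoxy]triisopropylsilane | CC(C)[Si](C(C)C)(C(C)C)OCCc1cc(OC)c(OC)c(I)c1I
F2 | step 8 | 2-iodo-5,6-dimethoxy-3-[2-(triisopropylsilyloxy)ethyl]phenylmagnesium chloride | CC(C)[Si](C(C)C)(C(C)C)OCCc1cc(OC)c(OC)c([Mg]Cl)c1I
F3 | step 8 | [2-(3-bromo-2-iodo-4,5-dimethoxyphenyl)ethoxy]triisopropylsilane | CC(C)[Si](C(C)C)(C(C)C)OCCc1cc(OC)c(OC)c(Br)c1I
F4 | step 8 | 2-bromo-3,4-dimethoxy-6-[2-(triisopropylsilyloxy)ethyl]phenylmagnesium chloride | CC(C)[Si](C(C)C)(C(C)C)OCCc1cc(OC)c(OC)c(Br)c1[Mg]Cl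
F5 | step 10 | 2-(2,3-dibromo-4,5-dimethoxyphenyl)ethyl acetate | CC(=O)OCCc1cc(OC)c(OC)c(Br)c1Br
F6 | step 10 | 2-(2,3-dibromo-4,5-dihydroxyphenyl)ethyl acetate | CC(=O)OCCc1cc(O)c(O)c(Br)c1Br
F7 | step 11 | 2-(4,5-dibromo-2,2-dimethyl-1,3-benzodioxol-6-yl)ethanol | OCCc1cc2OC(C)(C)Oc2c(Br)c1Br
F8 | step 11 | 2-(4,5-dibromo-2,2-dimethyl-1,3-benzodioxol-6-yl)ethyl hydrogen sulfate | O=S(=O)(O)OCCc1cc2OC(C)(C)Oc2c(Br)c1Br
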